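## Structural features

The target 23 is a 2,3-dihydrobenzofuran neolignan ester. Ring A (the benzo ring) is fused to the dihydrofuran through C3a and C7a, carries a methoxy group at C7 and, at C5, a three-carbon chain whose terminal oxygen is acylated by (E)-ferulic acid. C2 bears a 4-hydroxy-3-methoxyphenyl group (ring B) and C3 a hydroxymethyl group. These two adjacent stereocentres, (2R,3S), are trans and are the only stereogenic elements. The fragile parts are the (E)-cinnamate ester (no hydrogenation, hydride or strong base once it is in place), the two free phenols, and the C2–O1 bond, a p-hydroxybenzyl aryl ether that can open to a quinone methide under acid or strong base. The real difficulty is twofold: to fix the C2/C3 pair in absolute and relative terms without relying on a reversible ring closure, and to place four different substituents on ring A with unambiguous regiochemistry while keeping two primary alcohols apart. The key step exploits the O1–C7a aryl ether bond. It lies ortho to the C7 methoxy group, and cutting it turns O1 into a secondary benzylic hydroxyl in an open-chain 1,2-diaryl-propane-1,3-diol whose two centres have the syn relationship of an aldol adduct. A second feature is used once the ring is closed: C5–H is the only aromatic C–H of the core whose two neighbours are both C–H, so a sterically governed C–H borylation can single it out.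

## Logic of the disconnections

23 to 22: the two O–Si bonds (ring B phenol oxygen and the C3 hydroxymethyl oxygen) are cut last. Silicon keeps the ring B phenol from becoming a phenoxide para to C2–O1 and keeps the C3 hydroxymethyl distinct from the chain hydroxyl. One fluoride step then ends the synthesis. The demand is a buffered fluoride source that spares the cinnamate and the benzylic aryl ether.

22 to 20 and 21: the CH2–O bond of the ester is cut. Introducing the cinnamate this late means it never meets hydride, borane, peroxide or palladium hydride, and 21 can be used without protection. The forward step must alkylate the carboxylate and not the phenol of 21; the large acidity difference between the two under Mitsunobu activation of 20 provides this.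

20 to 18, then 16 and 17, then 15: three cuts in a row. First the terminal C–O bond of the chain (hydroboration–oxidation of a terminal alkene), then the C5–CH2 bond (cross-coupling of an arylboronate with 17), then the C5–B bond (C–H borylation). Cutting at C5 is justified because C5–H is the only unflanked aromatic C–H in 15, so ring A can come from the simple 1 with no substituent at that position. The demands are steric control by the iridium catalyst and a coupling that does not move the allyl double bond into conjugation. The boronate is used directly as the nucleophile, which avoids a halodeboronation with a copper dihalide in hot protic medium on a bis-silyl ether with two electron-rich rings.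

15 to 14: the O1–C7a bond is cut. This opens the only ring that is not aromatic and leaves an acyclic syn diol derivative. Its two stereocentres are not touched by the forward reaction, so the ring stereochemistry becomes a question of acyclic stereocontrol. The forward step must arylate the secondary oxygen only, with retention, at a C–Br bond flanked on both sides.

14 to 13 to 12: the primary O–Si bond is cut, then the primary alcohol is taken back to the N-acyl group of an auxiliary. This reveals an aldol adduct. The demands are silylation of the primary hydroxyl only and a reduction that is faster than retro-aldol cleavage or enolisation.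

12 to 7 and 9: the bond between the two stereocentres (C2–C3 in dihydrobenzofuran numbering) is cut. One aldol addition then creates both centres under control of the auxiliary and joins ring A to ring B. The forward step needs a Z enolate and the (R)-configured auxiliary to deliver the (2R,3R) syn adduct.

7 to 4 and 5, and 4 to 3 to 2 to 1: the N–acyl bond is cut, then the arylacetic acid is reduced to the benzaldehyde by removing one carbon (C=C of an enol ether, Wittig). The gain is a cheap aromatic aldehyde that already holds bromine between the side chain and the methoxy group. The demand is a homologation that leaves the aryl bromide alone.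

9 to 8: one O–Si bond is cut. The phenol of 8 must be masked before the boron enolate is used.

## Other disconnections considered

Alternative 1: The cut is the C3–C3a bond, with the C3 substituent taken back to the ester oxidation level. The precursor is the ring-expanded (2R)-flavanone A1, in which ring A is bonded to the carbonyl carbon.
- Forward key step: A1 would be treated with PhI(OAc)2 and catalytic H2SO4 in HC(OMe)3. The enol ether of the ketone is attacked at C3 by trivalent iodine. Loss of iodobenzene is assisted by a 1,2-shift of the ring A carbon from C4 to C3, and the resulting dialkoxycarbenium ion collapses to the methyl ester A2.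
- In its favour: ring A arrives with the C5 chain and the C7 methoxy group in place, so no aryl halide next to a methoxy group and no late C–H functionalisation are needed. The trans arrangement of A2 is the thermodynamic one and can be corrected by epimerisation next to the ester. The core is reached in few steps.
- Against it here: the only source of absolute configuration is C2 of A1. That centre can racemise by reversible ring opening under the acidic conditions of the rearrangement, the more so with an electron-rich ring B. Migration of ring B from C2 to C3 and dehydrogenation of the C2–C3 bond would compete, and both electron-rich rings are exposed to an oxidant. After the key step the ester must be reduced and both benzyl ethers removed by hydrogenolysis before the cinnamate can be attached, which leaves two primary alcohols and a phenol to be told apart.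
- Comparison: on steps to the bicyclic core and on regiochemical certainty in ring A this alternative is the better one. Mechanistically the two plans are opposite: here the stereocentres sit on the reacting atoms, in the chosen plan they are spectators. The chosen plan is therefore safer for the (2R,3S) pair, and also better in the end game because its three oxygen functions are already differentiated.

Alternative 2: The cut removes two bonds of ring A, C3a–C7a and C4–C5. Ring A is taken back to a 2-pyrone whose C3 oxygen carries the chiral side chain ending in a terminal alkyne (A3).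
- Forward key step: heating A3 would bring about intramolecular [4+2] cycloaddition of the alkyne across pyrone C3 and C6. The bridged lactone then loses CO2 in a retro-[4+2] step, and the benzene ring of A4 appears together with the dihydrofuran ring.
- In its favour: every ring A substituent is placed by the pyrone (its C4 methoxy becomes C7–OMe, its C6 chain becomes the C5 chain), so regiochemistry is not a matter of selectivity. Loss of CO2 makes the step irreversible. The stereocentres lie in the tether and not at reacting atoms.
- Against it here: A3 is demanding. A 3-hydroxy-2-pyrone would have to be O-alkylated at a secondary, p-silyloxy-substituted benzylic carbon of defined configuration, a centre that ionises easily, and the neighbouring propargylic centre is base-sensitive. A donor-substituted diene and an unactivated alkyne are poorly matched, so high temperature would be needed, at which the benzylic C–O bond of the tether may ionise or eliminate. The route would be longer.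
- Comparison: it is the better plan on ring A regiochemistry and on convergency (two rings in one step). It is the equal of the chosen plan in that the stereocentres are spectators, and about equal in the end game (one benzyl ether on the chain oxygen, orthogonal to the silyl ethers, though its hydrogenolysis puts the benzylic C2–O1 bond at some risk). The chosen plan is better on access to the precursor, on mildness and on step count.

Alternative 3: The cut is the O1–C2 bond, the alkyl side of the same ether whose aryl side the chosen plan cuts. The precursor A5 has the ring A phenol masked as a MOM ether and a free benzylic carbinol of either configuration.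
- Forward key step: TsOH in methanol would remove the MOM group and ionise the carbinol to a cation stabilised by the p-benzyloxy ring B. The free phenol then attacks anti to the C3 substituent to give the trans product A6.
- In its favour: only the C3 centre has to be made selectively, since both carbinol epimers converge. The ring A oxygen and the C5 chain come with the building block. No transition metal is needed and the step is biomimetic.
- Against it here: the C2 configuration results from a facial preference in a cation, helped by equilibration through reversible ionisation, and not from a stereospecific event. Trans should dominate, but its degree is not assured. The cation can be intercepted by methanol or by an electron-rich ring. Both benzyl ethers must again be removed by hydrogenolysis before esterification, after which the ring B phenol competes with the chain alcohol.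
- Comparison: it is the better plan in stereochemical economy (one centre instead of two), in tolerance of a poor diastereomer ratio and in needing no metal. It is equal or slightly shorter in steps, because no borylation and allylation are needed. The chosen plan is better in that trans follows by necessity from a syn aldol plus retention, and in that its basic, non-polar conditions never generate a cation at C2.

Key step: step 9

Remark on the chemistry: the target is read as the (2R,3S)-trans isomer with an E cinnamate. The key-step precursor 14 is then the (1R,2S) syn alcohol and the aldol adduct 12 is (2R,3R), which calls for the (R)-4-benzyl oxazolidinone 5. The change of descriptor at the aryl-bearing carbon between 12 and 13 is a CIP effect only, and the structures of 14 and 15 need no correction. Compounds 1, 5, 8, 17 and 21 are taken as purchasable; if acid 4 is bought, steps 1 to 3 fall away.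

## Route

Step 1
Reactants: 1 2-bromo-3-methoxybenzaldehyde
Product: 2 2-bromo-1-methoxy-3-(2-methoxyethenyl)benzene (E/Z mixture)
Conditions: Ph3P(CH2OMe)Cl, KOtBu, THF, 0 °C to rt
Reagents that add atoms: (methoxymethyl)triphenylphosphonium chloride, COC[P+](c1ccccc1)(c1ccccc1)c1ccccc1.[Cl-]
Why: Wittig olefination with the non-stabilised methoxymethylene ylide adds one carbon to the aldehyde; the E/Z mixture is of no consequence because both isomers hydrolyse to the same aldehyde.

Step 2
Reactants: 2 2-bromo-1-methoxy-3-(2-methoxyethenyl)benzene
Product: 3 2-(2-bromo-3-methoxyphenyl)acetaldehyde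
Conditions: 2 M HCl, THF, 50 °C; used crude
Reagents that add atoms: water, O
Why: Acid-catalysed enol ether hydrolysis (C-protonation, hydration of the oxocarbenium ion, loss of methanol) unmasks the arylacetaldehyde, which is carried on without purification because it enolises and self-condenses easily.

Step 3
Reactants: 3 2-(2-bromo-3-methoxyphenyl)acetaldehyde
Product: 4 2-(2-bromo-3-methoxyphenyl)acetic acid
Conditions: NaClO2, NaH2PO4, 2-methyl-2-butene, t-BuOH/H2O, 0 °C to rt
Reagents that add atoms: sodium chlorite, [Na+].[O-]Cl=O
Why: Pinnick oxidation takes the aldehyde to the acid under mildly acidic conditions that leave the aryl bromide alone; 2-methyl-2-butene removes HOCl and so prevents chlorination of the anisole ring.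

Step 4
Reactants: 4 2-(2-bromo-3-methoxyphenyl)acetic acid; 5 (R)-4-benzyl-1,3-oxazolidin-2-one
Product: 7 (R)-4-benzyl-3-[2-(2-bromo-3-methoxyphenyl)acetyl]-1,3-oxazolidin-2-one, via mixed pivalic anhydride 6 (not isolated)
Conditions: PivCl, Et3N, THF, −20 °C; then LiCl, 5, −20 °C to rt
Reagents that add atoms: none
Why: Mixed-anhydride N-acylation of the oxazolidinone, assisted by LiCl and Et3N, avoids an acid chloride and with it ketene formation from the arylacetyl unit; the nitrogen attacks the less hindered arylacetyl carbonyl of 6.

Step 5
Reactants: 8 vanillin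
Product: 9 3-methoxy-4-(triisopropylsilyloxy)benzaldehyde
Conditions: TIPSCl, imidazole, DMF, rt
Reagents that add atoms: chlorotriisopropylsilane, CC(C)[Si](Cl)(C(C)C)C(C)C
Why: Imidazole-promoted silylation of the phenol gives a base-tolerant, fluoride-labile ether; the bulky TIPS group is chosen to survive carbonate at 110 °C in step 9 and to leave with the other silyl group in the last step.

Step 6
Reactants: 7 (R)-4-benzyl-3-[2-(2-bromo-3-methoxyphenyl)acetyl]-1,3-oxazolidin-2-one; 9 3-methoxy-4-(triisopropylsilyloxy)benzaldehyde
Product: 12 (R)-4-benzyl-3-[(2R,3R)-2-(2-bromo-3-methoxyphenyl)-3-hydroxy-3-(3-methoxy-4-triisopropylsilyloxyphenyl)propanoyl]-1,3-oxazolidin-2-one, via Z-dibutylboron enolate 10 (not isolated), via dibutylboron aldolate 11 (not isolated)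
Conditions: Bu2BOTf, iPr2NEt, CH2Cl2, 0 °C; then 9, −78 to 0 °C; pH 7 buffer, MeOH, 30% H2O2, 0 °C
Reagents that add atoms: none
Why: Evans syn-aldol reaction: soft enolisation gives the Z-boron enolate 10, which adds to 9 through a chair Zimmerman–Traxler transition state on the enolate face opposite the benzyl group of the dipole-minimised (R)-auxiliary, setting the (2R,3R) syn pair that becomes C3 and C2. Oxidative work-up cleaves the boron aldolate 11.

Step 7
Reactants: 12 (R)-4-benzyl-3-[(2R,3R)-2-(2-bromo-3-methoxyphenyl)-3-hydroxy-3-(3-methoxy-4-triisopropylsilyloxyphenyl)propanoyl]-1,3-oxazolidin-2-one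
Product: 13 (1R,2S)-2-(2-bromo-3-methoxyphenyl)-1-(3-methoxy-4-triisopropylsilyloxyphenyl)propane-1,3-diol
Conditions: LiBH4, MeOH (1 equiv), THF, 0 °C
Reagents that add atoms: none
Why: Reductive cleavage of the imide by LiBH4 at the exocyclic carbonyl gives the primary alcohol and releases the auxiliary 5 for recovery; at 0 °C hydride transfer should be faster than retro-aldol cleavage or enolisation, so both centres are kept.

Step 8
Reactants: 13 (1R,2S)-2-(2-bromo-3-methoxyphenyl)-1-(3-methoxy-4-triisopropylsilyloxyphenyl)propane-1,3-diol
Product: 14 (1R,2S)-2-(2-bromo-3-methoxyphenyl)-1-(3-methoxy-4-triisopropylsilyloxyphenyl)-3-(triisopropylsilyloxy)propan-1-ol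
Conditions: TIPSCl, imidazole, CH2Cl2, 0 °C to rt
Reagents that add atoms: chlorotriisopropylsilane, CC(C)[Si](Cl)(C(C)C)C(C)C
Why: Sterically controlled silylation: TIPSCl should react only at the primary hydroxyl, because the secondary benzylic hydroxyl is flanked by two aryl-bearing carbons; the oxygen to be arylated is then the only free one.

Step 9
Reactants: 14 (1R,2S)-2-(2-bromo-3-methoxyphenyl)-1-(3-methoxy-4-triisopropylsilyloxyphenyl)-3-(triisopropylsilyloxy)propan-1-ol
Product: 15 (2R,3S)-7-methoxy-2-(3-methoxy-4-triisopropylsilyloxyphenyl)-3-(triisopropylsilyloxymethyl)-2,3-dihydrobenzofuran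
Conditions: CuI (10 mol%), 1,10-phenanthroline (20 mol%), Cs2CO3, degassed toluene, 110 °C
Reagents that add atoms: none
Why: Cs2CO3 converts the secondary benzylic hydroxyl into its alkoxide, which binds the phenanthroline complex of CuI as a monovalent copper alkoxide; the ortho C7a–Br bond then adds oxidatively, and C–O reductive elimination from the trivalent copper aryl alkoxide forms O1–C7a and returns the catalyst. The closest known reaction type is the Ullmann-type copper-catalysed intramolecular O-arylation of aliphatic alcohols with aryl bromides to 2,3-dihydrobenzofurans. The dihydrofuran ring closes in a 5-exo sense: the oxygen attacks the aromatic carbon and bromide leaves outside the new ring. No stereocentre is created; the C–O bond of the carbinol and all bonds to the neighbouring carbon stay intact, so arylation occurs with retention and the syn (1R,2S) aldol relationship becomes the (2R,3S)-trans arrangement of the aryl and silyloxymethyl groups. Three selectivities are needed. The site is fixed because there is only one C–Br bond, placed between the side chain and the methoxy group. The choice between the two oxygens, either of which could close a five-membered ring, is secured by the TIPS ether on the primary oxygen, whose bulk together with the non-polar solvent disfavours a 1,5 O-to-O silyl shift. Oxidation of the carbinol to the ketone with reduction of the C–Br bond is avoided by using copper, which has little tendency to β-hydride elimination, under degassed conditions.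

Step 10
Reactants: 15 (2R,3S)-7-methoxy-2-(3-methoxy-4-triisopropylsilyloxyphenyl)-3-(triisopropylsilyloxymethyl)-2,3-dihydrobenzofuran
Product: 16 (2R,3S)-7-methoxy-2-(3-methoxy-4-triisopropylsilyloxyphenyl)-5-(4,4,5,5-tetramethyl-1,3,2-dioxaborolan-2-yl)-3-(triisopropylsilyloxymethyl)-2,3-dihydrobenzofuran
Conditions: [Ir(cod)(OMe)]2 (1.5 mol%), 4,4'-di-tert-butyl-2,2'-bipyridine (3 mol%), B2pin2, cyclohexane, 80 °C
Reagents that add atoms: bis(pinacolato)diboron, CC1(C)OB(OC1(C)C)B1OC(C)(C)C(C)(C)O1
Why: Iridium-catalysed aromatic C–H borylation through a tris(boryl)iridium species is governed by sterics and avoids C–H bonds ortho to a substituent. C5–H is the only C–H of 15 with two C–H neighbours (C4–H and C6–H are each ortho to a substituent, as is every C–H of ring B), so boron should enter at C5 only.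

Step 11
Reactants: 16 (2R,3S)-7-methoxy-2-(3-methoxy-4-triisopropylsilyloxyphenyl)-5-(4,4,5,5-tetramethyl-1,3,2-dioxaborolan-2-yl)-3-(triisopropylsilyloxymethyl)-2,3-dihydrobenzofuran; 17 allyl bromide
Product: 18 (2R,3S)-5-allyl-7-methoxy-2-(3-methoxy-4-triisopropylsilyloxyphenyl)-3-(triisopropylsilyloxymethyl)-2,3-dihydrobenzofuran
Conditions: Pd(PPh3)4 (5 mol%), K2CO3, THF/H2O, 65 °C
Reagents that add atoms: none
Why: Suzuki–Miyaura coupling of the arylboronate with an allylic electrophile (oxidative addition of 17 to zerovalent palladium to a π-allyl complex, base-assisted transmetalation, reductive elimination) forms the C5–CH2 bond; aqueous carbonate is used instead of fluoride to keep both silyl ethers.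

Step 12
Reactants: 18 (2R,3S)-5-allyl-7-methoxy-2-(3-methoxy-4-triisopropylsilyloxyphenyl)-3-(triisopropylsilyloxymethyl)-2,3-dihydrobenzofuran
Product: 20 3-[(2R,3S)-7-methoxy-2-(3-methoxy-4-triisopropylsilyloxyphenyl)-3-(triisopropylsilyloxymethyl)-2,3-dihydrobenzofuran-5-yl]propan-1-ol, via B-alkyl-9-BBN adduct 19 (not isolated)
Conditions: 9-BBN, THF, 0 °C to rt; then 3 M aq NaOAc, 30% H2O2, 0 °C to rt
Reagents that add atoms: hydrogen peroxide, OO
Why: Anti-Markovnikov hydroboration with the bulky 9-BBN puts boron on the terminal carbon, and peroxide oxidation (1,2-shift of carbon from boron to oxygen) gives the primary alcohol; acetate buffering keeps hydroxide away from the aryl silyl ether.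

Step 13
Reactants: 20 3-[(2R,3S)-7-methoxy-2-(3-methoxy-4-triisopropylsilyloxyphenyl)-3-(triisopropylsilyloxymethyl)-2,3-dihydrobenzofuran-5-yl]propan-1-ol; 21 (E)-ferulic acid
Product: 22 3-[(2R,3S)-7-methoxy-2-(3-methoxy-4-triisopropylsilyloxyphenyl)-3-(triisopropylsilyloxymethyl)-2,3-dihydrobenzofuran-5-yl]propyl (E)-3-(4-hydroxy-3-methoxyphenyl)prop-2-enoate
Conditions: PPh3, DIAD, THF, 0 °C to rt
Reagents that add atoms: none
Why: Mitsunobu esterification: the primary alcohol is activated as an alkoxyphosphonium ion and displaced by the carboxylate. The carboxyl group of 21 is several pKa units more acidic than its phenol, so the carboxylate is the nucleophile and no phenol protection is needed.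

Step 14
Reactants: 22 3-[(2R,3S)-7-methoxy-2-(3-methoxy-4-triisopropylsilyloxyphenyl)-3-(triisopropylsilyloxymethyl)-2,3-dihydrobenzofuran-5-yl]propyl (E)-3-(4-hydroxy-3-methoxyphenyl)prop-2-enoate
Product: 23 3-[(2R,3S)-2-(4-hydroxy-3-methoxyphenyl)-3-(hydroxymethyl)-7-methoxy-2,3-dihydrobenzofuran-5-yl]propyl (E)-3-(4-hydroxy-3-methoxyphenyl)prop-2-enoate
Conditions: TBAF, AcOH (1:1), THF, 0 °C to rt
Reagents that add atoms: none
Why: Fluoride-induced desilylation through pentacoordinate silicates removes both TIPS groups; acetic acid buffering keeps the cinnamate ester and the p-hydroxybenzyl aryl ether (C2–O1) away from free phenoxide or alkoxide, and C2 and C3 are not touched.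

## Compound list

1 | 2-bromo-3-methoxybenzaldehyde | COc1cccc(C=O)c1Br | starting material
2 | 2-bromo-1-methoxy-3-(2-methoxyethenyl)benzene (E/Z mixture, geometry not defined) | COC=Cc1cccc(OC)c1Br | intermediate
3 | 2-(2-bromo-3-methoxyphenyl)acetaldehyde | COc1cccc(CC=O)c1Br | intermediate
4 | 2-(2-bromo-3-methoxyphenyl)acetic acid | COc1cccc(CC(=O)O)c1Br | intermediate
5 | (R)-4-benzyl-1,3-oxazolidin-2-one | O=C1N[C@H](Cc2ccccc2)CO1 | starting material
6 | 2-(2-bromo-3-methoxyphenyl)acetic 2,2-dimethylpropanoic anhydride | COc1cccc(CC(=O)OC(=O)C(C)(C)C)c1Br | intermediate (not isolated)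
7 | (R)-4-benzyl-3-[2-(2-bromo-3-methoxyphenyl)acetyl]-1,3-oxazolidin-2-one | COc1cccc(CC(=O)N2[C@H](Cc3ccccc3)COC2=O)c1Br | intermediate
8 | vanillin | COc1cc(C=O)ccc1O | starting material
9 | 3-methoxy-4-(triisopropylsilyloxy)benzaldehyde | COc1cc(C=O)ccc1O[Si](C(C)C)(C(C)C)C(C)C | intermediate
10 | (R)-4-benzyl-3-[(Z)-2-(2-bromo-3-methoxyphenyl)-1-(dibutylboryloxy)ethenyl]-1,3-oxazolidin-2-one | COc1cccc(/C=C(\OB(CCCC)CCCC)N2[C@H](Cc3ccccc3)COC2=O)c1Br | intermediate (not isolated)
11 | (R)-4-benzyl-3-[(2R,3R)-2-(2-bromo-3-methoxyphenyl)-3-(dibutylboryloxy)-3-(3-methoxy-4-triisopropylsilyloxyphenyl)propanoyl]-1,3-oxazolidin-2-one | COc1cccc([C@@H](C(=O)N2[C@H](Cc3ccccc3)COC2=O)[C@H](c2ccc(O[Si](C(C)C)(C(C)C)C(C)C)c(OC)c2)OB(CCCC)CCCC)c1Br | intermediate (not isolated)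
12 | (R)-4-benzyl-3-[(2R,3R)-2-(2-bromo-3-methoxyphenyl)-3-hydroxy-3-(3-methoxy-4-triisopropylsilyloxyphenyl)propanoyl]-1,3-oxazolidin-2-one | COc1cccc([C@@H](C(=O)N2[C@H](Cc3ccccc3)COC2=O)[C@H](c2ccc(O[Si](C(C)C)(C(C)C)C(C)C)c(OC)c2)O)c1Br | intermediate
13 | (1R,2S)-2-(2-bromo-3-methoxyphenyl)-1-(3-methoxy-4-triisopropylsilyloxyphenyl)propane-1,3-diol | COc1cccc([C@@H](CO)[C@H](c2ccc(O[Si](C(C)C)(C(C)C)C(C)C)c(OC)c2)O)c1Br | intermediate
14 | (1R,2S)-2-(2-bromo-3-methoxyphenyl)-1-(3-methoxy-4-triisopropylsilyloxyphenyl)-3-(triisopropylsilyloxy)propan-1-ol | COc1cccc([C@@H](CO[Si](C(C)C)(C(C)C)C(C)C)[C@H](c2ccc(O[Si](C(C)C)(C(C)C)C(C)C)c(OC)c2)O)c1Br | intermediate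
15 | (2R,3S)-7-methoxy-2-(3-methoxy-4-triisopropylsilyloxyphenyl)-3-(triisopropylsilyloxymethyl)-2,3-dihydrobenzofuran | c1cc(OC)c2c(c1)[C@@H](CO[Si](C(C)C)(C(C)C)C(C)C)[C@H](c1ccc(O[Si](C(C)C)(C(C)C)C(C)C)c(OC)c1)O2 | intermediate
16 | (2R,3S)-7-methoxy-2-(3-methoxy-4-triisopropylsilyloxyphenyl)-5-(4,4,5,5-tetramethyl-1,3,2-dioxaborolan-2-yl)-3-(triisopropylsilyloxymethyl)-2,3-dihydrobenzofuran | CC1(C)OB(c2cc(OC)c3c(c2)[C@@H](CO[Si](C(C)C)(C(C)C)C(C)C)[C@H](c2ccc(O[Si](C(C)C)(C(C)C)C(C)C)c(OC)c2)O3)OC1(C)C | intermediate
17 | allyl bromide (3-bromoprop-1-ene) | C=CCBr | starting material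
18 | (2R,3S)-5-allyl-7-methoxy-2-(3-methoxy-4-triisopropylsilyloxyphenyl)-3-(triisopropylsilyloxymethyl)-2,3-dihydrobenzofuran | C=CCc1cc(OC)c2c(c1)[C@@H](CO[Si](C(C)C)(C(C)C)C(C)C)[C@H](c1ccc(O[Si](C(C)C)(C(C)C)C(C)C)c(OC)c1)O2 | intermediate
19 | 9-{3-[(2R,3S)-7-methoxy-2-(3-methoxy-4-triisopropylsilyloxyphenyl)-3-(triisopropylsilyloxymethyl)-2,3-dihydrobenzofuran-5-yl]propyl}-9-borabicyclo[3.3.1]nonane | C1CCC2CCCC1B2CCCc1cc(OC)c2c(c1)[C@@H](CO[Si](C(C)C)(C(C)C)C(C)C)[C@H](c1ccc(O[Si](C(C)C)(C(C)C)C(C)C)c(OC)c1)O2 | intermediate (not isolated)
20 | 3-[(2R,3S)-7-methoxy-2-(3-methoxy-4-triisopropylsilyloxyphenyl)-3-(triisopropylsilyloxymethyl)-2,3-dihydrobenzofuran-5-yl]propan-1-ol | OCCCc1cc(OC)c2c(c1)[C@@H](CO[Si](C(C)C)(C(C)C)C(C)C)[C@H](c1ccc(O[Si](C(C)C)(C(C)C)C(C)C)c(OC)c1)O2 | intermediate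
21 | (E)-ferulic acid | COc1cc(/C=C/C(=O)O)ccc1O | starting material
22 | 3-[(2R,3S)-7-methoxy-2-(3-methoxy-4-triisopropylsilyloxyphenyl)-3-(triisopropylsilyloxymethyl)-2,3-dihydrobenzofuran-5-yl]propyl (E)-3-(4-hydroxy-3-methoxyphenyl)prop-2-enoate | COc1cc(/C=C/C(=O)OCCCc2cc(OC)c3c(c2)[C@@H](CO[Si](C(C)C)(C(C)C)C(C)C)[C@H](c2ccc(O[Si](C(C)C)(C(C)C)C(C)C)c(OC)c2)O3)ccc1O | intermediate
23 | 3-[(2R,3S)-2-(4-hydroxy-3-methoxyphenyl)-3-(hydroxymethyl)-7-methoxy-2,3-dihydrobenzofuran-5-yl]propyl (E)-3-(4-hydroxy-3-methoxyphenyl)prop-2-enoate | COc1cc(/C=C/C(=O)OCCCc2cc(OC)c3c(c2)[C@@H](CO)[C@H](c2ccc(O)c(OC)c2)O3)ccc1O | target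

## Step count and least certain steps

Total: 14 steps. Longest linear sequence: 13 steps (steps 1 to 4 and 6 to 14, from 1); step 5 is the only branch.

Step 9 (key step).
- Most likely to go wrong: slow oxidative addition at a C–Br bond flanked by the side chain and the methoxy group, leading to stalled conversion or protodebromination. A base-induced 1,5 O-to-O silyl shift would expose the primary alkoxide, which can close an isomeric five-membered ring. Silyl transfer from the ring B phenol oxygen to the alkoxide is also possible at 110 °C.
- Fallback (sets out from 14, returns at 15): the bond formed is changed from O1–C7a to O1–C2. Bromine–lithium exchange on the lithium alkoxide of 14 (n-BuLi, 2.2 equiv, THF, −78 °C) and trapping with B(OMe)3 would give, after aqueous work-up, the arylboronic acid (1R,2S)-2-(2-borono-3-methoxyphenyl)-1-(3-methoxy-4-triisopropylsilyloxyphenyl)-3-(triisopropylsilyloxy)propan-1-ol F1. This is oxidised without purification (H2O2, aq NaOAc) to the phenol (1R,2S)-2-(2-hydroxy-3-methoxyphenyl)-1-(3-methoxy-4-triisopropylsilyloxyphenyl)-3-(triisopropylsilyloxy)propan-1-ol F2. Catalytic camphorsulfonic acid in CH2Cl2 at 0 °C should then ionise the p-silyloxybenzylic carbinol, and the phenol should close the ring anti to the C3 substituent (acid-catalysed dehydrative cyclisation through a benzylic cation) to give 15. C3 is not involved, so enantiomeric purity is kept, and a cis isomer, if formed, is a separable diastereomer.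

Step 6.
- Most likely to go wrong: reversal of the aldol addition during warming and oxidative work-up, because the electron-rich aldehyde is a weak acceptor and the aryl-stabilised enolate a good leaving group. The result would be incomplete conversion and erosion of the syn selectivity.
- Fallback (sets out from 4, returns at 13): 4 is coupled with (R)-4-benzyl-1,3-thiazolidine-2-thione (EDC·HCl, DMAP, CH2Cl2) to the thioimide (R)-1-(4-benzyl-2-thioxo-1,3-thiazolidin-3-yl)-2-(2-bromo-3-methoxyphenyl)ethan-1-one F3. Its titanium enolate (TiCl4, iPr2NEt, N-methylpyrrolidinone, CH2Cl2, −78 to 0 °C) should add to 9 through a non-chelated chair transition state with the same facial sense, giving (2R,3R)-1-[(R)-4-benzyl-2-thioxo-1,3-thiazolidin-3-yl]-2-(2-bromo-3-methoxyphenyl)-3-hydroxy-3-(3-methoxy-4-triisopropylsilyloxyphenyl)propan-1-one F4. The activated thioimide is reduced directly with NaBH4 (THF/EtOH, 0 °C) to 13.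

Step 10.
- Most likely to go wrong: slow C–H activation of an electron-rich, heavily substituted arene, or minor borylation ortho to the C7 methoxy group, giving incomplete conversion or a regioisomeric mixture.
- Fallback (sets out from 15, returns at 18): electrophilic bromination with NBS (MeCN, 0 °C). C5 is para to the ring oxygen O1, whose lone pair is held in conjugation, and is the least hindered activated position, so the bromide (2R,3S)-5-bromo-7-methoxy-2-(3-methoxy-4-triisopropylsilyloxyphenyl)-3-(triisopropylsilyloxymethyl)-2,3-dihydrobenzofuran F5 should be favoured. Stille coupling with Bu3SnCH2CH=CH2 (Pd(PPh3)4, toluene, 100 °C) then gives 18. This is second choice because selectivity between two electron-rich rings is then a matter of degree and not of a steric rule.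

Step 13.
- Most likely to go wrong: competing O-alkylation of the phenol of 21 by the activated alcohol, and difficult separation of the product from the phosphine oxide and hydrazide by-products.
- Fallback (sets out from 20 and 21, returns at 23): 21 is silylated on both oxygens (TIPSCl, imidazole, DMF) to triisopropylsilyl (E)-3-(3-methoxy-4-triisopropylsilyloxyphenyl)prop-2-enoate F6. The silyl ester is hydrolysed selectively (AcOH, THF/H2O) to (E)-3-(3-methoxy-4-triisopropylsilyloxyphenyl)prop-2-enoic acid F7. Steglich esterification of 20 with F7 (EDC·HCl, DMAP, CH2Cl2) gives 3-[(2R,3S)-7-methoxy-2-(3-methoxy-4-triisopropylsilyloxyphenyl)-3-(triisopropylsilyloxymethyl)-2,3-dihydrobenzofuran-5-yl]propyl (E)-3-(3-methoxy-4-triisopropylsilyloxyphenyl)prop-2-enoate F8. All three silyl groups are then removed with TBAF/AcOH in THF to give 23.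

## Further compounds

F1 | step 9 | (1R,2S)-2-(2-borono-3-methoxyphenyl)-1-(3-methoxy-4-triisopropylsilyloxyphenyl)-3-(triisopropylsilyloxy)propan-1-ol | COc1cccc([C@@H](CO[Si](C(C)C)(C(C)C)C(C)C)[C@H](c2ccc(O[Si](C(C)C)(C(C)C)C(C)C)c(OC)c2)O)c1B(O)O
F2 | step 9 | (1R,2S)-2-(2-hydroxy-3-methoxyphenyl)-1-(3-methoxy-4-triisopropylsilyloxyphenyl)-3-(triisopropylsilyloxy)propan-1-ol | COc1cccc([C@@H](CO[Si](C(C)C)(C(C)C)C(C)C)[C@H](c2ccc(O[Si](C(C)C)(C(C)C)C(C)C)c(OC)c2)O)c1O
F3 | step 6 | (R)-1-(4-benzyl-2-thioxo-1,3-thiazolidin-3-yl)-2-(2-bromo-3-methoxyphenyl)ethan-1-one | COc1cccc(CC(=O)N2[C@H](Cc3ccccc3)CSC2=S)c1Br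
F4 | step 6 | (2R,3R)-1-[(R)-4-benzyl-2-thioxo-1,3-thiazolidin-3-yl]-2-(2-bromo-3-methoxyphenyl)-3-hydroxy-3-(3-methoxy-4-triisopropylsilyloxyphenyl)propan-1-one | COc1cccc([C@@H](C(=O)N2[C@H](Cc3ccccc3)CSC2=S)[C@H](c2ccc(O[Si](C(C)C)(C(C)C)C(C)C)c(OC)c2)O)c1Br
F5 | step 10 | (2R,3S)-5-bromo-7-methoxy-2-(3-methoxy-4-triisopropylsilyloxyphenyl)-3-(triisopropylsilyloxymethyl)-2,3-dihydrobenzofuran | Brc1cc(OC)c2c(c1)[C@@H](CO[Si](C(C)C)(C(C)C)C(C)C)[C@H](c1ccc(O[Si](C(C)C)(C(C)C)C(C)C)c(OC)c1)O2
F6 | step 13 | triisopropylsilyl (E)-3-(3-methoxy-4-triisopropylsilyloxyphenyl)prop-2-enoate | COc1cc(/C=C/C(=O)O[Si](C(C)C)(C(C)C)C(C)C)ccc1O[Si](C(C)C)(C(C)C)C(C)C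
F7 | step 13 | (E)-3-(3-methoxy-4-triisopropylsilyloxyphenyl)prop-2-enoic acid | COc1cc(/C=C/C(=O)O)ccc1O[Si](C(C)C)(C(C)C)C(C)C
F8 | step 13 | 3-[(2R,3S)-7-methoxy-2-(3-methoxy-4-triisopropylsilyloxyphenyl)-3-(triisopropylsilyloxymethyl)-2,3-dihydrobenzofuran-5-yl]propyl (E)-3-(3-methoxy-4-triisopropylsilyloxyphenyl)prop-2-enoate | COc1cc(/C=C/C(=O)OCCCc2cc(OC)c3c(c2)[C@@H](CO[Si](C(C)C)(C(C)C)C(C)C)[C@H](c2ccc(O[Si](C(C)C)(C(C)C)C(C)C)c(OC)c2)O3)ccc1O[Si](C(C)C)(C(C)C)C(C)C
A1 | alternative 1 | (2R)-2-(4-benzyloxy-3-methoxyphenyl)-6-(3-benzyloxypropyl)-8-methoxy-2,3-dihydro-4H-chromen-4-one | O=C1C[C@H](c2ccc(OCc3ccccc3)c(OC)c2)Oc2c(OC)cc(CCCOCc3ccccc3)cc21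
A2 | alternative 1 | methyl (2R,3R)-2-(4-benzyloxy-3-methoxyphenyl)-5-(3-benzyloxypropyl)-7-methoxy-2,3-dihydrobenzofuran-3-carboxylate (trans) | c1ccccc1COCCCc1cc(OC)c2c(c1)[C@@H](C(=O)OC)[C@H](c1ccc(OCc3ccccc3)c(OC)c1)O2
A3 | alternative 2 | 6-(3-benzyloxypropyl)-3-{(1R,2S)-1-[4-(tert-butyldimethylsilyloxy)-3-methoxyphenyl]-2-(tert-butyldimethylsilyloxymethyl)but-3-ynyloxy}-4-methoxy-2H-pyran-2-one | O=c1oc(CCCOCc2ccccc2)cc(OC)c1O[C@@H](c1ccc(O[Si](C)(C)C(C)(C)C)c(OC)c1)[C@H](CO[Si](C)(C)C(C)(C)C)C#C
A4 | alternative 2 | (2R,3S)-5-(3-benzyloxypropyl)-2-[4-(tert-butyldimethylsilyloxy)-3-methoxyphenyl]-3-(tert-butyldimethylsilyloxymethyl)-7-methoxy-2,3-dihydrobenzofuran | c1ccccc1COCCCc1cc(OC)c2c(c1)[C@@H](CO[Si](C)(C)C(C)(C)C)[C@H](c1ccc(O[Si](C)(C)C(C)(C)C)c(OC)c1)O2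
A5 | alternative 3 | (2S)-2-[5-(3-benzyloxypropyl)-3-methoxy-2-(methoxymethoxy)phenyl]-1-(4-benzyloxy-3-methoxyphenyl)-3-(tert-butyldiphenylsilyloxy)propan-1-ol (either C1 epimer) | COCOc1c(OC)cc(CCCOCc2ccccc2)cc1[C@@H](CO[Si](c1ccccc1)(c1ccccc1)C(C)(C)C)C(O)c1ccc(OCc2ccccc2)c(OC)c1
A6 | alternative 3 | (2R,3S)-2-(4-benzyloxy-3-methoxyphenyl)-5-(3-benzyloxypropyl)-3-(tert-butyldiphenylsilyloxymethyl)-7-methoxy-2,3-dihydrobenzofuran | c1ccccc1COCCCc1cc(OC)c2c(c1)[C@@H](CO[Si](c1ccccc1)(c1ccccc1)C(C)(C)C)[C@H](c1ccc(OCc3ccccc3)c(OC)c1)O2
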